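The route rests on cutting the single bond between C18 and C20 (chain numbered from the ketone carbon C5 to the tetronate ring carbon C21, methyl C19 on C18). Through this one bond the lone stereocentre C18 is attached to the exocyclic CH of the E-configured ylidene on the furanone ring. A palladium-catalysed Suzuki–Miyaura coupling of a configurationally defined secondary alkyltrifluoroborate with an (E)-iodomethylene tetronate forms this bond, fixing the C18 configuration by invertive transmetalation and carrying the C20=C21 geometry over unchanged. The precursor pair is the (E)-5-(iodomethylene)-4-methoxy-3-methylfuranone 8 and the open-chain potassium (R)-trifluoroborate 26, which already holds the furyl ketone and both chain alkenes.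

Key step: step 12

Remarks on the chemistry (assumptions and design choices):
- Transmetalation of the unactivated secondary alkyltrifluoroborate under Pd/P(t-Bu)3 is assumed to be invertive, so the (R)-borate is made; with a retentive ligand system the (S)-borate, from (+)-sparteine in step 5, would be used.
- The target is (S) at C18 and E at both C8=C10 and C20=C21; the (R)-borate, the (E)-iodide and the coupled methyl ether are consistent with this.
- The C8=C10 alkene is made by a Carroll rearrangement of a secondary allylic alcohol, because a tertiary allylic ester would not control its geometry.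
- The boron-bearing chain is shortened by using allylboronic acid pinacol ester in the lithiation–borylation and a chemoselective B-alkyl Suzuki coupling.
- Compounds 5, 19, 21 and 22 are racemic; their stereocentres are destroyed downstream.

Step 1
Reactants: 1 3-(trimethylsilyl)propiolic acid; 2 methyl propanoate
Product: 5 methyl 2-methyl-3-oxo-5-(trimethylsilyl)pent-4-ynoate (racemic), via 3-(trimethylsilyl)propioloyl chloride 3 (not isolated), via lithium enolate of methyl propanoate 4 (not isolated)
Conditions: (COCl)2, cat. DMF, CH2Cl2, 0 °C to rt, evaporate; 2 (2.2 equiv), LiN(i-Pr)2 (2.2 equiv), THF, −78 °C, then add 3; 1 M HCl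
Reagents that add atoms: none
Why: Crossed Claisen acylation of a pre-formed ester enolate by an acid chloride; the second equivalent of enolate deprotonates the more acidic β-keto ester and shields it from further attack, and the silyl cap hinders conjugate addition to the ynone.

Step 2
Reactants: 5 methyl 2-methyl-3-oxo-5-(trimethylsilyl)pent-4-ynoate
Product: 6 methyl (E)-3-methoxy-2-methyl-5-(trimethylsilyl)pent-2-en-4-ynoate
Conditions: K2CO3, Me2SO4, DMF, 0 °C to rt
Reagents that add atoms: dimethyl sulfate, COS(=O)(=O)OC
Why: O-Alkylation of a β-keto ester enolate, in which the dissociated potassium enolate prefers the W-shape (enolate oxygen anti to the ester) and the hard sulfate reacts at oxygen of this hindered delocalised enolate, so OMe should end trans to CO2Me and the alkyne cis to it; a minor geometric isomer would be removed by chromatography.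

Step 3
Reactants: 6 methyl (E)-3-methoxy-2-methyl-5-(trimethylsilyl)pent-2-en-4-ynoate
Product: 7 (E)-3-methoxy-2-methylpent-2-en-4-ynoic acid
Conditions: LiOH·H2O (4 equiv), THF/MeOH/H2O, rt to 40 °C; then 1 M HCl to pH 3, 0 °C
Reagents that add atoms: lithium hydroxide, [Li+].[OH-]
Why: Ester saponification under which the C(sp)–Si bond is also cleaved, so acid and terminal alkyne are unmasked together; base does not disturb the enol ether geometry.

Step 4
Reactants: 7 (E)-3-methoxy-2-methylpent-2-en-4-ynoic acid
Product: 8 (E)-5-(iodomethylene)-4-methoxy-3-methylfuran-2(5H)-one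
Conditions: I2 (3 equiv), NaHCO3, MeCN, rt, dark; aq. Na2S2O3
Reagents that add atoms: iodine, II
Why: Iodolactonisation in the 5-exo-dig mode, in which the carboxylate opens the iodonium of the terminal alkyne at the internal carbon from the side opposite iodine, so iodine ends trans to the ring oxygen (E) as a direct result of anti addition.

Step 5
Reactants: 9 ethyl N,N-diisopropylcarbamate; 10 allylboronic acid pinacol ester
Product: 13 (R)-4,4,5,5-tetramethyl-2-(pent-4-en-2-yl)-1,3,2-dioxaborolane, via (S)-1-lithioethyl N,N-diisopropylcarbamate 11 (not isolated), via lithium (S)-allyl[1-(diisopropylcarbamoyloxy)ethyl]pinacolatoborate 12 (not isolated)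
Conditions: s-BuLi, (−)-sparteine, Et2O, −78 °C, 5 h; 10, −78 °C, 1 h; MgBr2·OEt2, Et2O, reflux
Reagents that add atoms: none
Why: Sparteine-mediated enantioselective lithiation followed by lithiation–borylation: the pro-S proton is removed, the configurationally stable lithio carbamate is borylated with retention, and the allyl group migrates from boron to carbon anti to the departing carbamate (1,2-metallate rearrangement, inversion), which sets the boron-bearing centre as R.

Step 6
Reactants: 14 ethyl acetate; 15 2,3-dibromopropene
Product: 17 ethyl 4-bromopent-4-enoate, via lithium enolate of ethyl acetate 16 (not isolated)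
Conditions: LiN(i-Pr)2, THF, −78 °C; 15, DMPU, −78 to −20 °C
Reagents that add atoms: none
Why: Ester enolate alkylation by an allylic bromide (direct and allylic-shift substitution give the same product here), with the vinylic bromide inert.

Step 7
Reactants: 17 ethyl 4-bromopent-4-enoate
Product: 18 4-bromopent-4-enal
Conditions: i-Bu2AlH (1.05 equiv), CH2Cl2, −78 °C; aq. potassium sodium tartrate
Reagents that add atoms: none
Why: Partial hydride reduction of an ester, which stops at the aluminium hemiacetal at −78 °C and releases the aldehyde on work-up.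

Step 8
Reactants: 18 4-bromopent-4-enal
Product: 19 6-bromo-2-methylhepta-1,6-dien-3-ol (racemic)
Conditions: CH2=C(CH3)MgBr, THF, −78 to 0 °C; then H2O
Reagents that add atoms: isopropenylmagnesium bromide, C=C(C)[Mg]Br
Why: Grignard 1,2-addition to an aldehyde; the carbinol centre is made racemic on purpose because it becomes sp2 in the next step.

Step 9
Reactants: 19 6-bromo-2-methylhepta-1,6-dien-3-ol; 20 ethyl 3-(furan-3-yl)-3-oxopropanoate
Product: 23 (E)-8-bromo-1-(furan-3-yl)-4-methylnona-4,8-dien-1-one, via 6-bromo-2-methylhepta-1,6-dien-3-yl 3-(furan-3-yl)-3-oxopropanoate 21 (not isolated), via (E)-8-bromo-2-(furan-3-carbonyl)-4-methylnona-4,8-dienoic acid 22 (not isolated)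
Conditions: cat. DMAP, toluene, 110 °C, 4 Å MS (−EtOH); then Ph2O, 170–180 °C (−CO2)
Reagents that add atoms: none
Why: Carroll rearrangement, in which the enol of the allyl β-keto ester undergoes a [3,3]-sigmatropic shift through a chair with the side chain on the carbinol carbon equatorial (an axial chain would clash with the enol OH), which should give the E-trisubstituted C8=C10 alkene before the β-keto acid loses CO2.

Step 10
Reactants: 13 (R)-4,4,5,5-tetramethyl-2-(pent-4-en-2-yl)-1,3,2-dioxaborolane; 23 (E)-8-bromo-1-(furan-3-yl)-4-methylnona-4,8-dien-1-one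
Product: 25 (R,E)-1-(furan-3-yl)-4-methyl-8-methylidene-12-(4,4,5,5-tetramethyl-1,3,2-dioxaborolan-2-yl)tridec-4-en-1-one, via (R)-9-[4-(4,4,5,5-tetramethyl-1,3,2-dioxaborolan-2-yl)pentyl]-9-borabicyclo[3.3.1]nonane 24 (not isolated)
Conditions: 13 (1.3 equiv), (9-BBN-H)2, THF, 0 °C to rt; then 23, PdCl2(dppf) (5 mol %), 3 M aq. K3PO4, THF/DMF, rt to 45 °C
Reagents that add atoms: none
Why: Hydroboration followed by B-alkyl Suzuki–Miyaura coupling: the borane adds anti-Markovnikov to the terminal alkene only and is consumed before the ketone is introduced, and under mild aqueous base only the primary alkyl-9-BBN transmetalates, the secondary pinacol boronate being inert, so C13–C15 forms and the stereocentre is untouched.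

Step 11
Reactants: 25 (R,E)-1-(furan-3-yl)-4-methyl-8-methylidene-12-(4,4,5,5-tetramethyl-1,3,2-dioxaborolan-2-yl)tridec-4-en-1-one
Product: 26 potassium (R,E)-trifluoro[13-(furan-3-yl)-10-methyl-6-methylidene-13-oxotridec-9-en-2-yl]borate
Conditions: 4.5 M aq. KHF2 (4 equiv), MeOH, rt; evaporate repeatedly from MeOH/H2O; acetone extraction, Et2O precipitation
Reagents that add atoms: potassium hydrogen difluoride, [K+].F[H-]F
Why: Ligand exchange at boron (pinacol boronate to trifluoroborate) that does not involve the boron-bearing carbon, so the R configuration is kept.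

Step 12
Reactants: 8 (E)-5-(iodomethylene)-4-methoxy-3-methylfuran-2(5H)-one; 26 potassium (R,E)-trifluoro[13-(furan-3-yl)-10-methyl-6-methylidene-13-oxotridec-9-en-2-yl]borate
Product: 27 (5E)-5-[(2S,9E)-13-(furan-3-yl)-2,10-dimethyl-6-methylidene-13-oxotridec-9-en-1-ylidene]-4-methoxy-3-methylfuran-2(5H)-one
Conditions: Pd(P(t-Bu)3)2 (10 mol %), K2CO3 (3 equiv), toluene/H2O, 60–80 °C, degassed, 8 in slight excess
Reagents that add atoms: none
Why: Proposed new method: zerovalent palladium bearing P(t-Bu)3 should insert into the C–I bond of 8 with retention of the alkene geometry, the borate 26 is released slowly as the boronic acid by K2CO3/H2O and hands its secondary alkyl group to palladium through an open (SE2, back-side) transition state with inversion at C18, and reductive elimination forms the C18–C20 bond. The closest known reaction type is the stereospecific invertive Suzuki–Miyaura coupling of enantioenriched unactivated secondary alkyltrifluoroborates with aryl chlorides under the same ligand, next to Suzuki couplings of 5-(halomethylene)furanones with arylboron partners that keep the exocyclic geometry; the pairing of a secondary alkylboron with this alkenyl iodide has not been shown. No ring is closed. The one new stereocentre, C18, is controlled by the configuration of the borate (R in the reagent, S in the product through inversion), and the C20=C21 geometry is inherited from the iodide. The step needs transfer of the intact secondary alkyl group without β-hydride elimination and re-insertion (which would give the linear isomer joined through C19) and without E/Z leakage; the bulky electron-rich phosphine keeps palladium low-coordinate so that reductive elimination outruns β-hydride elimination, and in the E-iodide palladium sits trans to the ring oxygen, so a syn β-acyloxy elimination that would open the lactone has no accessible geometry. Mild carbonate base, little water and 60–80 °C are chosen because the alkenyl iodide adds to palladium far more easily than an aryl chloride and the enol lactone must not be hydrolysed.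

Step 13
Reactants: 27 (5E)-5-[(2S,9E)-13-(furan-3-yl)-2,10-dimethyl-6-methylidene-13-oxotridec-9-en-1-ylidene]-4-methoxy-3-methylfuran-2(5H)-one
Product: 28 (5E)-5-[(2S,9E)-13-(furan-3-yl)-2,10-dimethyl-6-methylidene-13-oxotridec-9-en-1-ylidene]-4-hydroxy-3-methylfuran-2(5H)-one (CNP0018618.1)
Conditions: LiCl (5 equiv), DMF, 80 °C; then cold 0.5 M HCl
Reagents that add atoms: none
Why: Nucleophilic O-demethylation of a vinylogous methyl carbonate (Krapcho-type substitution by chloride at the methyl group) that releases the stabilised lithium tetronate; the neutral conditions should leave the ketone, the furan, the alkenes, C18 and the ylidene geometry alone.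

Compound list
1 | 3-(trimethylsilyl)propiolic acid | C[Si](C)(C)C#CC(=O)O | starting material
2 | methyl propanoate | CCC(=O)OC | starting material
3 | 3-(trimethylsilyl)propioloyl chloride | C[Si](C)(C)C#CC(=O)Cl | intermediate
4 | lithium enolate of methyl propanoate (geometry immaterial) | CC=C(OC)O[Li] | intermediate
5 | methyl 2-methyl-3-oxo-5-(trimethylsilyl)pent-4-ynoate (racemic) | COC(=O)C(C)C(=O)C#C[Si](C)(C)C | intermediate
6 | methyl (E)-3-methoxy-2-methyl-5-(trimethylsilyl)pent-2-en-4-ynoate | COC(=O)/C(C)=C(/OC)C#C[Si](C)(C)C | intermediate
7 | (E)-3-methoxy-2-methylpent-2-en-4-ynoic acid | OC(=O)/C(C)=C(/OC)C#C | intermediate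
8 | (E)-5-(iodomethylene)-4-methoxy-3-methylfuran-2(5H)-one | I/C=C1/OC(=O)C(C)=C1OC | intermediate
9 | ethyl N,N-diisopropylcarbamate | CCOC(=O)N(C(C)C)C(C)C | starting material
10 | allylboronic acid pinacol ester | C=CCB1OC(C)(C)C(C)(C)O1 | starting material
11 | (S)-1-lithioethyl N,N-diisopropylcarbamate (sparteine complex) | C[C@H]([Li])OC(=O)N(C(C)C)C(C)C | intermediate
12 | lithium (S)-allyl[1-(diisopropylcarbamoyloxy)ethyl]pinacolatoborate | C[C@H]([B-]1(CC=C)OC(C)(C)C(C)(C)O1)OC(=O)N(C(C)C)C(C)C.[Li+] | intermediate
13 | (R)-4,4,5,5-tetramethyl-2-(pent-4-en-2-yl)-1,3,2-dioxaborolane | C[C@H](CC=C)B1OC(C)(C)C(C)(C)O1 | intermediate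
14 | ethyl acetate | CCOC(C)=O | starting material
15 | 2,3-dibromopropene | C=C(Br)CBr | starting material
16 | lithium enolate of ethyl acetate | C=C(OCC)O[Li] | intermediate
17 | ethyl 4-bromopent-4-enoate | CCOC(=O)CCC(Br)=C | intermediate
18 | 4-bromopent-4-enal | O=CCCC(Br)=C | intermediate
19 | 6-bromo-2-methylhepta-1,6-dien-3-ol (racemic) | C=C(C)C(O)CCC(Br)=C | intermediate
20 | ethyl 3-(furan-3-yl)-3-oxopropanoate | CCOC(=O)CC(=O)c1ccoc1 | starting material
21 | 6-bromo-2-methylhepta-1,6-dien-3-yl 3-(furan-3-yl)-3-oxopropanoate (racemic) | C=C(C)C(CCC(Br)=C)OC(=O)CC(=O)c1ccoc1 | intermediate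
22 | (E)-8-bromo-2-(furan-3-carbonyl)-4-methylnona-4,8-dienoic acid (racemic) | OC(=O)C(C/C(C)=C/CCC(Br)=C)C(=O)c1ccoc1 | intermediate
23 | (E)-8-bromo-1-(furan-3-yl)-4-methylnona-4,8-dien-1-one | O=C(c1ccoc1)CC/C(C)=C/CCC(Br)=C | intermediate
24 | (R)-9-[4-(4,4,5,5-tetramethyl-1,3,2-dioxaborolan-2-yl)pentyl]-9-borabicyclo[3.3.1]nonane | C[C@H](CCCB1C2CCCC1CCC2)B1OC(C)(C)C(C)(C)O1 | intermediate
25 | (R,E)-1-(furan-3-yl)-4-methyl-8-methylidene-12-(4,4,5,5-tetramethyl-1,3,2-dioxaborolan-2-yl)tridec-4-en-1-one | O=C(c1ccoc1)CC/C(C)=C/CCC(=C)CCC[C@@H](C)B1OC(C)(C)C(C)(C)O1 | intermediate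
26 | potassium (R,E)-trifluoro[13-(furan-3-yl)-10-methyl-6-methylidene-13-oxotridec-9-en-2-yl]borate | O=C(c1ccoc1)CC/C(C)=C/CCC(=C)CCC[C@@H](C)[B-](F)(F)F.[K+] | intermediate
27 | (5E)-5-[(2S,9E)-13-(furan-3-yl)-2,10-dimethyl-6-methylidene-13-oxotridec-9-en-1-ylidene]-4-methoxy-3-methylfuran-2(5H)-one | O=C(c1ccoc1)CC/C(C)=C/CCC(=C)CCC[C@H](C)/C=C1/OC(=O)C(C)=C1OC | intermediate
28 | (5E)-5-[(2S,9E)-13-(furan-3-yl)-2,10-dimethyl-6-methylidene-13-oxotridec-9-en-1-ylidene]-4-hydroxy-3-methylfuran-2(5H)-one (CNP0018618.1) | C=C(CC/C=C(\C)CCC(=O)c1ccoc1)CCC[C@H](C)/C=C1/OC(=O)C(C)=C1O | target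

Total step count: 13. Longest linear sequence: 8 steps (steps 6, 7, 8, 9, 10, 11, 12, 13).

Steps most likely to fail

1. Step 12 (proposed new method).
- Transmetalation of the secondary alkylboron may be too slow, so that protodeboronation dominates.
- β-Hydride elimination with re-insertion may scramble the alkyl group, or the configuration at C18 may erode.
- The enol lactone may be hydrolysed, or its geometry lost, under the basic aqueous conditions.

The fallback is a stereoretentive Negishi coupling of a configurationally defined secondary alkylzinc with the same alkenyl iodide, a known reaction type for alkenyl iodides; it sets out from 13 and comes back at 27. Boronate 13 would be oxidised with NaBO3·4H2O in THF/H2O (retention) to (R)-pent-4-en-2-ol F1. An Appel iodination (I2, PPh3, imidazole, CH2Cl2, 0 °C) would turn this with inversion into (S)-4-iodopent-1-ene F2. Iodine–lithium exchange with t-BuLi at −100 °C in pentane/Et2O should give, with retention, [(S)-pent-4-en-2-yl]lithium F3. This is trapped at once with Me3SiCH2ZnBr·LiBr as [(S)-pent-4-en-2-yl][(trimethylsilyl)methyl]zinc F4. Coupling of F4 with iodide 8 under Pd(PPh3)4 in THF (−25 °C to rt) should proceed with retention at carbon and at the alkene to give (S,E)-4-methoxy-3-methyl-5-(2-methylpent-4-en-1-ylidene)furan-2(5H)-one F5. Hydroboration of the terminal alkene of F5 with 9-BBN-H gives the 9-BBN adduct of F5 F6, and B-alkyl Suzuki–Miyaura coupling of F6 with bromide 23 (PdCl2(dppf), aq. K3PO4, as in step 10) would deliver 27. One inversion (Appel) replaces the inversion of the key step, so the same (R)-boronate 13 serves.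

2. Step 4.
- Iodine may attack the electron-rich enol ether carbon next to the carboxylate (ipso-iodination with loss of CO2) instead of the alkyne.
- Closure may take the 6-endo course to an iodopyranone.

The fallback changes the nucleophile from the carboxylate to a neutral ester carbonyl; it sets out from 7 and comes back at 8. Acid 7 would be esterified (Boc2O, cat. DMAP, t-BuOH) to tert-butyl (E)-3-methoxy-2-methylpent-2-en-4-ynoate F7. Electrophilic iodocyclisation of F7 with ICl in CH2Cl2 (−78 to 0 °C) should close the ring through the carbonyl oxygen of the vinylogous carbonate, again anti to iodine, with loss of the tert-butyl group as 2-methylpropene, to give 8. Decarboxylative iodination is not possible in the ester, and the push–pull alkene is less nucleophilic.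

3. Step 2.
- Methylation may occur at carbon instead of oxygen.
- O-methylation may occur from the chelated enolate geometry, placing OMe cis to the ester and giving an isomer that cannot lactonise.

The fallback builds the enol ether first and introduces the alkyne by cross-coupling with retention; it sets out from 2 and comes back at 6. Methyl propanoate 2 would be formylated (HCO2Me, NaH, THF) to methyl 2-methyl-3-oxopropanoate sodium enolate F8, and O-methylated in the same pot (Me2SO4) to methyl (E)-3-methoxy-2-methylacrylate F9. Ester-directed vinylic lithiation of F9 (LiN(i-Pr)2, THF, −90 °C) at the β-hydrogen cis to the ester would give methyl (E)-3-lithio-3-methoxy-2-methylacrylate F10. Quenching F10 with I2 gives methyl (Z)-3-iodo-3-methoxy-2-methylacrylate F11. Sonogashira coupling of F11 with ethynyltrimethylsilane (PdCl2(PPh3)2, CuI, Et3N, THF, rt) proceeds with retention and would give 6 with the alkyne cis to the ester by construction.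

Further compounds
F1 | step 12 | (R)-pent-4-en-2-ol | C[C@@H](O)CC=C
F2 | step 12 | (S)-4-iodopent-1-ene | C[C@H](I)CC=C
F3 | step 12 | [(S)-pent-4-en-2-yl]lithium | C[C@H]([Li])CC=C
F4 | step 12 | [(S)-pent-4-en-2-yl][(trimethylsilyl)methyl]zinc | C[C@H]([Zn]C[Si](C)(C)C)CC=C
F5 | step 12 | (S,E)-4-methoxy-3-methyl-5-(2-methylpent-4-en-1-ylidene)furan-2(5H)-one | C=CC[C@H](C)/C=C1/OC(=O)C(C)=C1OC
F6 | step 12 | 9-BBN adduct of F5, (S,E)-5-[5-(9-borabicyclo[3.3.1]nonan-9-yl)-2-methylpentylidene]-4-methoxy-3-methylfuran-2(5H)-one | B1(C2CCCC1CCC2)CCC[C@H](C)/C=C1/OC(=O)C(C)=C1OC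
F7 | step 4 | tert-butyl (E)-3-methoxy-2-methylpent-2-en-4-ynoate | CC(C)(C)OC(=O)/C(C)=C(/OC)C#C
F8 | step 2 | methyl 2-methyl-3-oxopropanoate sodium enolate | COC(=O)C(C)=C[O-].[Na+]
F9 | step 2 | methyl (E)-3-methoxy-2-methylacrylate | COC(=O)/C(C)=C/OC
F10 | step 2 | methyl (E)-3-lithio-3-methoxy-2-methylacrylate | COC(=O)/C(C)=C(\[Li])OC
F11 | step 2 | methyl (Z)-3-iodo-3-methoxy-2-methylacrylate | COC(=O)/C(C)=C(\I)OC
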